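**Retrosynthetic overview**

1. The target is the 3,4-bis-vanilloyl ester of (−)-quinic acid. Both esters go on last, onto 1,5-quinide 16, whose γ-lactone masks CO2H and O5 together; one acid hydrolysis then opens the lactone and frees the phenols.
2. Quinide comes from 4,5-O-isopropylidenequinic acid 13, made from methylenecyclohexanol 9 by hydroxyl-directed dihydroxylation of the exocyclic alkene and oxidation of the new CH2OH to CO2H.
3. Key disconnection: the C2–C3 ring bond, closed by an intramolecular carbonyl-ene reaction of acyclic aldehyde 7 (C3 = CHO; C4, C5, C6 from D-threitol; a 2-methylallyl group holds C1, C2 and the future carboxyl carbon).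
4. Enabling feature: in the cyclohexane ring the carbinol C3 and the quaternary C1 with its exocyclic carboxyl carbon flank the C2 methylene, so C(carboxyl)–C1–C2–C3–O is a homoallylic-alcohol retron; O3 and O1 are cis-1,3, so the hydroxyl made in the key step can steer the oxygen onto C1.
5. Ring order: cyclohexane (step 6), then the temporary lactone ring (step 9, reopened in step 14). Aldehyde 7 comes in five steps from 2,3-O-isopropylidene-D-threitol 1 and isopropenylmagnesium bromide 4; acid chloride 19 is a two-step side branch from vanillic acid 17.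

Key step: step 6

Remark on the chemistry: the target is taken as the ester of natural (1S,3R,4S,5R)-quinic acid, as its stereodescriptors require (O1, O3, O4 on one ring face, O5 and CO2H on the other); quinic numbering (C1–C6) is used throughout.

**Route**

Step 1
Reactants: 1 2,3-O-isopropylidene-D-threitol [(4R,5R)-2,2-dimethyl-1,3-dioxolane-4,5-dimethanol]
Product: 2 [(4R,5R)-5-({[tert-butyl(dimethyl)silyl]oxy}methyl)-2,2-dimethyl-1,3-dioxolan-4-yl]methanol
Conditions: NaH (1.0 equiv), THF, 0 °C → rt; TBSCl (1.0 equiv)
Reagents that add atoms: tert-butyldimethylsilyl chloride, CC(C)(C)[Si](C)(C)Cl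
Why: O-silylation through the monosodium alkoxide of the C2-symmetric diol should stop at the mono-ether, and since the two hydroxyls are homotopic no regiochemical question arises.

Step 2
Reactants: 2 mono-TBS ether
Product: 3 [(4R,5R)-5-({[tert-butyl(dimethyl)silyl]oxy}methyl)-2,2-dimethyl-1,3-dioxolan-4-yl]methyl trifluoromethanesulfonate
Conditions: Tf2O, pyridine, CH2Cl2, −20 °C; used at once
Reagents that add atoms: trifluoromethanesulfonic anhydride, O=S(=O)(OS(=O)(=O)C(F)(F)F)C(F)(F)F
Why: O-sulfonylation of the primary alcohol gives the triflate, the leaving group reactive enough for substitution next to a β-oxygen; no stereocentre is touched.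

Step 3
Reactants: 3 primary triflate; 4 isopropenylmagnesium bromide
Product: 5 tert-butyl{[(4R,5R)-2,2-dimethyl-5-(2-methylprop-2-en-1-yl)-1,3-dioxolan-4-yl]methoxy}dimethylsilane
Conditions: 4 (3 equiv), CuBr·SMe2 (10 mol %), Et2O, −30 → 0 °C
Reagents that add atoms: none
Why: copper-catalysed Grignard cross-coupling (SN2 displacement of the primary triflate by an alkenylcuprate) should install the 2-methylallyl unit that carries C1, C2 and the carboxyl carbon, without affecting the two stereocentres.

Step 4
Reactants: 5 TBS ether
Product: 6 [(4R,5R)-2,2-dimethyl-5-(2-methylprop-2-en-1-yl)-1,3-dioxolan-4-yl]methanol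
Conditions: TBAF, THF, 0 °C → rt
Reagents that add atoms: none
Why: fluoride-mediated desilylation should free the primary alcohol and leave the acetonide and the alkene untouched.

Step 5
Reactants: 6 primary alcohol
Product: 7 (4S,5R)-2,2-dimethyl-5-(2-methylprop-2-en-1-yl)-1,3-dioxolane-4-carbaldehyde
Conditions: Dess–Martin periodinane, NaHCO3, CH2Cl2, 0 °C → rt; used crude
Reagents that add atoms: none
Why: buffered Dess–Martin oxidation should give the α-alkoxy aldehyde without epimerisation, the trans-dioxolane being the more stable arrangement in any case.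

Step 6
Reactants: 7 aldehyde
Product: 9 (3aR,4R,7aR)-2,2-dimethyl-6-methylidenehexahydro-1,3-benzodioxol-4-ol (trans-fused acetonide; hydroxyl axial and cis to the neighbouring acetonide oxygen), via chloro(methyl)aluminium alkoxide 8 (not isolated)
Conditions: Me2AlCl (1.5 equiv), CH2Cl2, −78 → −30 °C; then aq. KNaC4H4O6
Reagents that add atoms: none
Why: This is a concerted type 2 intramolecular carbonyl-ene reaction: Me2AlCl activates the aldehyde, the terminal alkene carbon (future C2) bonds to the carbonyl carbon (future C3) while a hydrogen of the allylic methyl passes to oxygen through a six-membered array, so that the methyl becomes the exocyclic methylene on C1, and the alcohol complex then loses methane to give alkoxide 8, which removes the proton source for alkene migration. The closest known reaction type is the Me2AlCl-promoted type 2 carbonyl-ene cyclisation of 5-methylhex-5-enals to 3-methylenecyclohexanols. The six-membered carbocycle closes exo with respect to the carbonyl and endo with respect to the ene double bond, through a chair that is trans-fused to the dioxolane with the C4–O and C5–O bonds equatorial. The new stereocentre C3 is controlled by this chair: only an axial C=O can reach the methyl hydrogen on C1 (an equatorial C=O is too far away for concerted transfer), and the axial orientation also keeps the carbonyl oxygen closest to O4 for aluminium coordination, so the hydroxyl should come out axial, cis to O4 and trans to O5. The step needs facial selectivity at the aldehyde and regioselective hydrogen transfer from the methyl group and not from a ring methylene; the first is secured by the rigid trans-acetonide that holds the two existing stereocentres diequatorial, the second by the bicyclic transition state, in which the C6 hydrogens cannot reach the oxygen.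

Step 7
Reactants: 9 methylenecyclohexanol
Product: 11 (3aR,4R,6S,7aR)-6-(hydroxymethyl)-2,2-dimethylhexahydro-1,3-benzodioxole-4,6-diol, via osmate ester TMEDA chelate 10 (not isolated)
Conditions: OsO4 (1.05 equiv), TMEDA (1.1 equiv), CH2Cl2, −78 °C; then aq. Na2SO3, THF, reflux
Reagents that add atoms: osmium tetroxide, O=[Os](=O)(=O)=O
Why: in this hydroxyl-directed dihydroxylation the axial C3–OH should hydrogen-bond to the OsO4·TMEDA complex and deliver it to the axial face of the exocyclic alkene, so the new tertiary C1–O bond forms cis-1,3 to O3 and the CH2OH group ends equatorial, cis to O5.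

Step 8
Reactants: 11 triol
Product: 13 4,5-O-isopropylidene-(−)-quinic acid [(3aR,4R,6S,7aR)-4,6-dihydroxy-2,2-dimethylhexahydro-1,3-benzodioxole-6-carboxylic acid], via α-hydroxy aldehyde 12 (not isolated)
Conditions: TEMPO (cat.), NaOCl (cat.), NaClO2, NaH2PO4/Na2HPO4 buffer (pH 6.7), MeCN, 35 °C
Reagents that add atoms: sodium chlorite, [Na+].[O-]Cl=O
Why: the TEMPO-catalysed oxidation, completed by a Pinnick-type chlorite oxidation of the aldehyde, is selective for the primary carbinol over the secondary C3–OH and tertiary C1–OH, and the near-neutral buffer should spare the trans-acetonide.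

Step 9
Reactants: 13 4,5-O-isopropylidenequinic acid
Product: 15 3,4-O-isopropylidene-1,5-quinide, via 3,4-O-isopropylidenequinic acid 14 (not isolated)
Conditions: TsOH·H2O (cat.), toluene–DMF, reflux, Dean–Stark
Reagents that add atoms: none
Why: acid-catalysed acetal migration should move the strained trans-4,5-acetonide to the cis-3,4-diol under thermodynamic control, and the freed O5 then lactonises with the cis carboxyl (Fischer-type lactonisation with azeotropic water removal); O3 cannot lactonise because it is trans to the carboxyl.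

Step 10
Reactants: 15 3,4-O-isopropylidene-1,5-quinide
Product: 16 1,5-quinide [(−)-quinic acid 1,5-lactone; free 1-, 3- and 4-OH]
Conditions: TFA–H2O (9:1), rt
Reagents that add atoms: none
Why: acid-catalysed acetal hydrolysis should remove the acetonide while the bicyclic γ-lactone survives short contact with aqueous TFA at room temperature.

Step 11
Reactants: 17 vanillic acid
Product: 18 4-acetoxy-3-methoxybenzoic acid
Conditions: Ac2O, 2 M NaOH (aq.), 0 °C; then HCl to pH 2
Reagents that add atoms: acetic anhydride, CC(=O)OC(C)=O
Why: Schotten–Baumann O-acetylation of the phenoxide masks the phenol, and any mixed anhydride at the carboxyl is hydrolysed on work-up.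

Step 12
Reactants: 18 4-acetoxy-3-methoxybenzoic acid
Product: 19 4-acetoxy-3-methoxybenzoyl chloride
Conditions: (COCl)2, DMF (cat.), CH2Cl2, 0 °C → rt; used crude
Reagents that add atoms: oxalyl chloride, ClC(=O)C(Cl)=O
Why: acid chloride formation by Vilsmeier-type activation is compatible with the aryl acetate.

Step 13
Reactants: 16 1,5-quinide; 19 4-acetoxy-3-methoxybenzoyl chloride
Product: 20 3,4-bis-O-(4-acetoxy-3-methoxybenzoyl)-1,5-quinide
Conditions: 19 (2.4 equiv), pyridine, DMAP (cat.), CH2Cl2, 0 °C → rt
Reagents that add atoms: none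
Why: DMAP-catalysed O-acylation with the acid chloride should esterify the two secondary hydroxyls, while the tertiary C1–OH is too hindered to react and O5 and the carboxyl stay locked in the lactone.

Step 14
Reactants: 20 protected diester lactone
Product: 21 Burkinabin A [3,4-di-O-vanilloyl-(−)-quinic acid]
Conditions: 2 M HCl (aq.)–THF (1:3), rt
Reagents that add atoms: water, O
Why: acid-catalysed hydrolysis should open the strained bicyclic lactone and cleave the two aryl acetates well before the secondary alkyl aroates react, and the acidic medium suppresses acyl migration to the freed 5-OH.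

**Compound list**

1 | 2,3-O-isopropylidene-D-threitol, (4R,5R)-2,2-dimethyl-1,3-dioxolane-4,5-dimethanol | OC[C@H]1OC(C)(C)O[C@@H]1CO | starting material
2 | [(4R,5R)-5-({[tert-butyl(dimethyl)silyl]oxy}methyl)-2,2-dimethyl-1,3-dioxolan-4-yl]methanol | OC[C@H]1OC(C)(C)O[C@@H]1CO[Si](C)(C)C(C)(C)C | intermediate
3 | [(4R,5R)-5-({[tert-butyl(dimethyl)silyl]oxy}methyl)-2,2-dimethyl-1,3-dioxolan-4-yl]methyl trifluoromethanesulfonate | FC(F)(F)S(=O)(=O)OC[C@H]1OC(C)(C)O[C@@H]1CO[Si](C)(C)C(C)(C)C | intermediate
4 | isopropenylmagnesium bromide | CC(=C)[Mg]Br | starting material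
5 | tert-butyl{[(4R,5R)-2,2-dimethyl-5-(2-methylprop-2-en-1-yl)-1,3-dioxolan-4-yl]methoxy}dimethylsilane | CC(=C)C[C@H]1OC(C)(C)O[C@@H]1CO[Si](C)(C)C(C)(C)C | intermediate
6 | [(4R,5R)-2,2-dimethyl-5-(2-methylprop-2-en-1-yl)-1,3-dioxolan-4-yl]methanol | CC(=C)C[C@H]1OC(C)(C)O[C@@H]1CO | intermediate
7 | (4S,5R)-2,2-dimethyl-5-(2-methylprop-2-en-1-yl)-1,3-dioxolane-4-carbaldehyde | CC(=C)C[C@H]1OC(C)(C)O[C@@H]1C=O | intermediate
8 | chloro(methyl)aluminium alkoxide of 9 | C=C1C[C@@H](O[Al](C)Cl)[C@H]2OC(C)(C)O[C@@H]2C1 | intermediate
9 | (3aR,4R,7aR)-2,2-dimethyl-6-methylidenehexahydro-1,3-benzodioxol-4-ol | C=C1C[C@@H](O)[C@H]2OC(C)(C)O[C@@H]2C1 | intermediate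
10 | cyclic osmate ester of 9 (hexavalent osmium glycolate spanning C1–O and the CH2–O, chelated by TMEDA) | O=[Os]1(=O)OC[C@]2(O1)C[C@@H](O)[C@H]3OC(C)(C)O[C@@H]3C2.CN(C)CCN(C)C | intermediate
11 | (3aR,4R,6S,7aR)-6-(hydroxymethyl)-2,2-dimethylhexahydro-1,3-benzodioxole-4,6-diol | OC[C@]1(O)C[C@@H](O)[C@H]2OC(C)(C)O[C@@H]2C1 | intermediate
12 | (3aR,4R,6S,7aR)-4,6-dihydroxy-2,2-dimethylhexahydro-1,3-benzodioxole-6-carbaldehyde | O=C[C@]1(O)C[C@@H](O)[C@H]2OC(C)(C)O[C@@H]2C1 | intermediate
13 | 4,5-O-isopropylidene-(−)-quinic acid | OC(=O)[C@]1(O)C[C@@H](O)[C@H]2OC(C)(C)O[C@@H]2C1 | intermediate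
14 | 3,4-O-isopropylidene-(−)-quinic acid | OC(=O)[C@]1(O)C[C@H]2OC(C)(C)O[C@H]2[C@H](O)C1 | intermediate
15 | 3,4-O-isopropylidene-1,5-quinide | O=C1O[C@H]2[C@@H]3OC(C)(C)O[C@@H]3C[C@]1(O)C2 | intermediate
16 | 1,5-quinide, (−)-quinic acid 1,5-lactone | O=C1O[C@H]2[C@H](O)[C@H](O)C[C@]1(O)C2 | intermediate
17 | vanillic acid | COc1cc(ccc1O)C(O)=O | starting material
18 | 4-acetoxy-3-methoxybenzoic acid | COc1cc(ccc1OC(C)=O)C(O)=O | intermediate
19 | 4-acetoxy-3-methoxybenzoyl chloride | COc1cc(ccc1OC(C)=O)C(Cl)=O | intermediate
20 | 3,4-bis-O-(4-acetoxy-3-methoxybenzoyl)-1,5-quinide | O=C1O[C@H]2[C@H](OC(=O)c3ccc(OC(C)=O)c(OC)c3)[C@H](OC(=O)c4ccc(OC(C)=O)c(OC)c4)C[C@]1(O)C2 | intermediate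
21 | Burkinabin A, 3,4-di-O-vanilloyl-(−)-quinic acid | COc1cc(C(=O)O[C@H]2[C@H](O)C[C@](O)(C(=O)O)C[C@H]2OC(=O)c2ccc(O)c(OC)c2)ccc1O | target

**Step count and risks**

Total step count: 14. Longest linear sequence: 12 (steps 1–10, 13, 14).

Steps most likely to fail:

- **Step 6 (carbonyl-ene ring closure).** The closure may leave the concerted path for a stepwise cationic one. That would erode the facial selectivity at C3, let the double bond slip into the ring or let chloride add, and long contact with the Lewis acid may open the acetonide. The fallback replaces the ene reaction by an intramolecular Hosomi–Sakurai allylation and sets out from triflate 3. Coupling of 3 (CuBr·SMe2 cat., Et2O) with [1-(trimethylsilylmethyl)ethenyl]magnesium bromide F1, made from purchased 2-bromo-3-(trimethylsilyl)propene and Mg, should give the allylsilane silyl ether F2. HF·pyridine in THF–pyridine should then give the allylsilane alcohol F3, and Dess–Martin oxidation the allylsilane aldehyde F4. SnCl4 in CH2Cl2 at −78 °C should close the same C2–C3 bond; the β-silyl cation can collapse only to the exocyclic alkene, and chelation of the aldehyde oxygen with O4 should favour the same axial alcohol. The fallback comes back to the route at 9.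

- **Step 7 (directed dihydroxylation).** Delivery through the hydrogen bond may be outrun by attack of the bulky osmium reagent on the open equatorial face, which would give poor facial selectivity at C1. The fallback delivers one oxygen covalently and brings in the second by SN2 opening; it sets out from 9. VO(acac)2 and tert-butyl hydroperoxide in toluene should epoxidise the homoallylic exocyclic alkene through the vanadate ester of the axial C3–OH, giving the spiro-epoxide F5 with the epoxide oxygen cis to O3. KOH in DMSO–water at 80 °C should then open the epoxide at its CH2 terminus and leave the C1–O bond untouched. The fallback comes back to the route at 11.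

- **Step 14 (global acid hydrolysis).** The aryl acetates and the lactone may hydrolyse so slowly that the vanilloyl esters are cleaved or migrate from O4 to O5 during the long exposure to acid, or the lactone opening may stall at equilibrium. The fallback is a lactone-free, benzyl-based endgame finished by neutral hydrogenolysis; it sets out from 15.
  - LiOH (1 equiv, THF–H2O, 0 °C) should open the lactone to the carboxylate of 14, which is alkylated in the same flask with BnBr in DMF to benzyl 3,4-O-isopropylidenequinate F6.
  - CbzCl, pyridine and DMAP should cap the 5-OH as benzyl 5-O-(benzyloxycarbonyl)-3,4-O-isopropylidenequinate F7.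
  - TFA–H2O should remove the acetonide to give benzyl 5-O-(benzyloxycarbonyl)quinate F8.
  - Acylation (pyridine, DMAP) with 4-(benzyloxy)-3-methoxybenzoyl chloride F9, made from purchased 4-(benzyloxy)-3-methoxybenzoic acid and (COCl)2, should give benzyl 3,4-bis-O-[4-(benzyloxy)-3-methoxybenzoyl]-5-O-(benzyloxycarbonyl)quinate F10.
  - H2 over Pd/C in EtOAc–MeOH should remove the benzyl ester, the carbonate and both benzyl ethers in one neutral step. The fallback comes back to the route at 21.

**Further compounds**

F1 | step 6 | [1-(trimethylsilylmethyl)ethenyl]magnesium bromide | C[Si](C)(C)CC(=C)[Mg]Br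
F2 | step 6 | tert-butyl{[(4R,5R)-2,2-dimethyl-5-{2-[(trimethylsilyl)methyl]prop-2-en-1-yl}-1,3-dioxolan-4-yl]methoxy}dimethylsilane | C[Si](C)(C)CC(=C)C[C@H]1OC(C)(C)O[C@@H]1CO[Si](C)(C)C(C)(C)C
F3 | step 6 | [(4R,5R)-2,2-dimethyl-5-{2-[(trimethylsilyl)methyl]prop-2-en-1-yl}-1,3-dioxolan-4-yl]methanol | C[Si](C)(C)CC(=C)C[C@H]1OC(C)(C)O[C@@H]1CO
F4 | step 6 | (4S,5R)-2,2-dimethyl-5-{2-[(trimethylsilyl)methyl]prop-2-en-1-yl}-1,3-dioxolane-4-carbaldehyde | C[Si](C)(C)CC(=C)C[C@H]1OC(C)(C)O[C@@H]1C=O
F5 | step 7 | spiro-epoxide of 9 (epoxide oxygen on C1 cis to the C3 hydroxyl, CH2 terminus equatorial) | C1O[C@]12C[C@@H](O)[C@H]3OC(C)(C)O[C@@H]3C2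
F6 | step 14 | benzyl 3,4-O-isopropylidenequinate | O=C(OCc1ccccc1)[C@]2(O)C[C@H]3OC(C)(C)O[C@H]3[C@H](O)C2
F7 | step 14 | benzyl 5-O-(benzyloxycarbonyl)-3,4-O-isopropylidenequinate | O=C(OCc1ccccc1)[C@]2(O)C[C@H]3OC(C)(C)O[C@H]3[C@H](OC(=O)OCc4ccccc4)C2
F8 | step 14 | benzyl 5-O-(benzyloxycarbonyl)quinate | O=C(OCc1ccccc1)[C@]2(O)C[C@@H](O)[C@@H](O)[C@H](OC(=O)OCc3ccccc3)C2
F9 | step 14 | 4-(benzyloxy)-3-methoxybenzoyl chloride | COc1cc(ccc1OCc2ccccc2)C(Cl)=O
F10 | step 14 | benzyl 3,4-bis-O-[4-(benzyloxy)-3-methoxybenzoyl]-5-O-(benzyloxycarbonyl)quinate | O=C(OCc1ccccc1)[C@]2(O)C[C@@H](OC(=O)c3ccc(OCc4ccccc4)c(OC)c3)[C@@H](OC(=O)c5ccc(OCc6ccccc6)c(OC)c5)[C@H](OC(=O)OCc7ccccc7)C2
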